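**Retrosynthetic overview**

- The anisoate is placed last, on the only secondary hydroxyl of a triol; the trans-diol comes from carotol by hydroxyl-directed epoxidation and anti opening with water.
- Carotol comes from its isopropenyl analogue, and both carbocycles of that compound are made in one flask from a monocyclic bromo-oxolane: E2 elimination, then Claisen ring expansion (seven-membered ring first), then carbonyl-ene closure (five-membered ring second).
- The bromo-oxolane comes from (3S,6E)-nerolidol by bromoetherification; nerolidol comes from (2E,6E)-farnesol by asymmetric epoxidation and reductive transposition.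
- The nerolidol carbinol centre is relayed to the quaternary ring-fusion carbon in the Claisen step and is then erased; every other stereocentre follows from that one.

Reading of the target used throughout: cis-fused hydroazulene with 8a-Me, 3a-OH and 3-iPr on one face, the 7-aroyloxy group on that same face and the 6-OH on the opposite face.

**Route**

Step 1
Reactants: 1 (2E,6E)-farnesol
Product: 2 [(2S,3S)-3-[(3E)-4,8-dimethylnona-3,7-dien-1-yl]-3-methyloxiran-2-yl]methanol
Conditions: Ti(OiPr)4 (5 mol%), L-(+)-diethyl tartrate (6 mol%), tBuOOH, 4 Å MS, CH2Cl2, −20 °C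
Reagents that add atoms: tert-butyl hydroperoxide, CC(C)(C)OO
Why: Sharpless asymmetric epoxidation, in which the titanium tartrate complex binds the allylic alcohol and delivers oxygen to one face of the 2,3-alkene only (L-(+)-tartrate gives 2S,3S) while the two remote alkenes are untouched.

Step 2
Reactants: 2 [(2S,3S)-3-[(3E)-4,8-dimethylnona-3,7-dien-1-yl]-3-methyloxiran-2-yl]methanol
Product: 3 (3S,6E)-nerolidol, (3S,6E)-3,7,11-trimethyldodeca-1,6,10-trien-3-ol
Conditions: Cp2TiCl2 (2.5 equiv), Zn dust, THF, rt
Reagents that add atoms: none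
Why: Reductive epoxy-alcohol to allylic-alcohol transposition, in which Cp2TiCl (trivalent titanium) opens the epoxide homolytically at C2, a second equivalent traps the radical and the C1 oxygen leaves by β-elimination, so the C3–O bond is never broken and the 3S centre is kept.

Step 3
Reactants: 3 (3S,6E)-nerolidol
Product: 4 (2S,5S)-2-[(2R)-2-bromo-6-methylhept-5-en-2-yl]-5-ethenyl-5-methyloxolane together with its (2R,5S)-2-[(2S)-2-bromo-6-methylhept-5-en-2-yl] diastereomer (about 1:1, used as the mixture)
Conditions: NBS (1.05 equiv), CH2Cl2, 0 °C, dark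
Reagents that add atoms: N-bromosuccinimide, O=C1CCC(=O)N1Br
Why: Bromoetherification, in which the tertiary hydroxyl captures the bromonium ion of the 6,7-alkene by 5-exo anti addition (the 10,11-alkene has no internal nucleophile and the vinyl group is less nucleophilic), so both diastereomers have ring oxygen and bromine anti across the former E-alkene, which is all the next step needs.

Step 4
Reactants: 4 the bromo-oxolane mixture
Product: 7 (3R,3aS,8aR)-6,8a-dimethyl-3-(prop-1-en-2-yl)-2,3,4,5,8,8a-hexahydroazulen-3a(1H)-ol, via enol ether 5 (not isolated), via cycloheptenone 6 (not isolated)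
Conditions: DBU (2 equiv), PhMe, 110 °C then 180 °C (sealed tube); cool to −78 °C, Me2AlCl (5 equiv), −78 to 0 °C, same flask
Reagents that add atoms: none
Why: Proposed new method: three known events are merged in one flask, namely anti E2 loss of HBr, which turns either diastereomer of 4 into the single E enol ether 5, then Claisen rearrangement of 5, in which the vinyl group can only reach the alkylidene carbon across its own face of the oxolane, so the ring expands to the cycloheptenone 6 and the 5S centre is relayed to the new quaternary carbon as R, and finally a Me2AlCl-promoted concerted carbonyl-ene reaction of the side-chain alkene, which closes the five-membered ring cis-fused (the tether can only reach the carbonyl face it sits on) with the hydroxyl cis to the isopropenyl group (hydrogen is passed to oxygen within a six-membered array); the closest known reactions are the thermal Claisen ring expansion of 2-alkylidene-5-vinyloxolanes to cyclohept-4-enones and the Me2AlCl-promoted ene cyclisation of unsaturated ketones.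

Step 5
Reactants: 7 (3R,3aS,8aR)-6,8a-dimethyl-3-(prop-1-en-2-yl)-2,3,4,5,8,8a-hexahydroazulen-3a(1H)-ol
Product: 8 (3R,3aS,8aR)-6,8a-dimethyl-3-(propan-2-yl)-2,3,4,5,8,8a-hexahydroazulen-3a(1H)-ol (carotol)
Conditions: H2 (1 atm), RhCl(PPh3)3 (5 mol%), PhH, rt
Reagents that add atoms: none
Why: Chemoselective homogeneous hydrogenation, in which RhCl(PPh3)3 reduces the 1,1-disubstituted isopropenyl alkene far faster than the trisubstituted ring alkene and no new stereocentre is formed.

Step 6
Reactants: 8 carotol
Product: 10 (3R,3aS,6R,7R,8aR)-6,8a-dimethyl-3-(propan-2-yl)decahydroazulene-3a,6,7-triol, via epoxide 9 (not isolated)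
Conditions: VO(acac)2 (3 mol%), tBuOOH, PhMe, rt; then THF–H2O, HClO4 (cat.), 0 °C to rt
Reagents that add atoms: tert-butyl hydroperoxide, CC(C)(C)OO; water, O
Why: Hydroxyl-directed epoxidation followed by acid-catalysed epoxide hydrolysis, in which the vanadate ester of the ring-fusion hydroxyl delivers oxygen to the alkene face it sits on, and water then opens the protonated epoxide at the tertiary carbon C6 with inversion (the syn hydroxyl cannot reach the backside), giving the trans-diol with 6-OH anti and 7-OH syn to the 3a-OH.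

Step 7
Reactants: 10 (3R,3aS,6R,7R,8aR)-6,8a-dimethyl-3-(propan-2-yl)decahydroazulene-3a,6,7-triol; 11 4-methoxybenzoyl chloride
Product: 12 (3R,3aS,6R,7R,8aR)-3a,6-dihydroxy-6,8a-dimethyl-3-(propan-2-yl)decahydroazulen-7-yl 4-methoxybenzoate
Conditions: 11 (1.3 equiv), DMAP (0.2 equiv), pyridine, CH2Cl2, 0 °C to rt
Reagents that add atoms: 4-methoxybenzoyl chloride (11), COc1ccc(cc1)C(Cl)=O
Why: DMAP-catalysed acylation (nucleophilic catalysis) takes the single secondary hydroxyl because the two tertiary hydroxyls react far more slowly, and no stereocentre is touched.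

**Compound list**

1 | (2E,6E)-farnesol, (2E,6E)-3,7,11-trimethyldodeca-2,6,10-trien-1-ol | CC(C)=CCC/C(C)=C/CC/C(C)=C/CO | starting material
2 | [(2S,3S)-3-[(3E)-4,8-dimethylnona-3,7-dien-1-yl]-3-methyloxiran-2-yl]methanol | CC(C)=CCC/C(C)=C/CC[C@]1(C)O[C@H]1CO | intermediate
3 | (3S,6E)-nerolidol, (3S,6E)-3,7,11-trimethyldodeca-1,6,10-trien-3-ol | CC(C)=CCC/C(C)=C/CC[C@](C)(O)C=C | intermediate
4 | (2S,5S)-2-[(2R)-2-bromo-6-methylhept-5-en-2-yl]-5-ethenyl-5-methyloxolane and (2R,5S)-2-[(2S)-2-bromo-6-methylhept-5-en-2-yl]-5-ethenyl-5-methyloxolane, about 1:1 | C=C[C@]1(C)CC[C@H](O1)[C@](C)(Br)CCC=C(C)C.C=C[C@]1(C)CC[C@@H](O1)[C@@](C)(Br)CCC=C(C)C | intermediate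
5 | (2E,5S)-5-ethenyl-5-methyl-2-(6-methylhept-5-en-2-ylidene)oxolane | C=C[C@]1(C)CC/C(O1)=C(/C)CCC=C(C)C | intermediate (not isolated)
6 | (2R)-2,5-dimethyl-2-(4-methylpent-3-en-1-yl)cyclohept-4-en-1-one | O=C1CCC(C)=CC[C@@]1(C)CCC=C(C)C | intermediate (not isolated)
7 | (3R,3aS,8aR)-6,8a-dimethyl-3-(prop-1-en-2-yl)-2,3,4,5,8,8a-hexahydroazulen-3a(1H)-ol | CC1=CC[C@@]2(C)CC[C@H](C(C)=C)[C@@]2(O)CC1 | intermediate
8 | (3R,3aS,8aR)-6,8a-dimethyl-3-(propan-2-yl)-2,3,4,5,8,8a-hexahydroazulen-3a(1H)-ol (carotol) | CC1=CC[C@@]2(C)CC[C@H](C(C)C)[C@@]2(O)CC1 | intermediate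
9 | (3R,3aS,6S,7R,8aR)-6,7-epoxy-6,8a-dimethyl-3-(propan-2-yl)decahydroazulen-3a-ol, epoxide oxygen on the face of the 3a-OH | O1[C@@H]2C[C@@]3(C)CC[C@H](C(C)C)[C@@]3(O)CC[C@]12C | intermediate (not isolated)
10 | (3R,3aS,6R,7R,8aR)-6,8a-dimethyl-3-(propan-2-yl)decahydroazulene-3a,6,7-triol | O[C@@H]1C[C@@]2(C)CC[C@H](C(C)C)[C@@]2(O)CC[C@@]1(C)O | intermediate
11 | 4-methoxybenzoyl chloride | COc1ccc(cc1)C(Cl)=O | starting material
12 | (3R,3aS,6R,7R,8aR)-3a,6-dihydroxy-6,8a-dimethyl-3-(propan-2-yl)decahydroazulen-7-yl 4-methoxybenzoate | COc1ccc(C(=O)O[C@@H]2C[C@@]3(C)CC[C@H](C(C)C)[C@@]3(O)CC[C@@]2(C)O)cc1 | target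

**Step count**

Total steps: 7. Longest linear sequence: 7 (1 to 12; 11 is bought).

**Steps most likely to fail, with fallbacks**

Step 4. The elimination may not go cleanly toward the ring carbon, an E/Z-scrambled enol ether would lower the ee, and the amine salts may blunt the Lewis acid in the ene stage. The fallback sets out from 4: the flask is worked up after the thermal stage (DBU, PhMe, 180 °C) and ketone 6 is isolated. TiCl4 in CH2Cl2 at −78 °C then closes the five-membered ring by a stepwise Prins cyclisation in which chloride caps the side-chain cation, giving (3S,3aS,8aR)-3-(2-chloropropan-2-yl)-6,8a-dimethyl-2,3,4,5,8,8a-hexahydroazulen-3a(1H)-ol F1. Radical dechlorination with Bu3SnH and AIBN in PhH at 80 °C gives 8, so the route is rejoined at 8 and step 5 is not needed.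

Step 6. The ring-fusion hydroxyl is only bishomoallylic, so oxygen delivery to its own face is not guaranteed, and the tertiary alcohol is acid-sensitive. The fallback sets out from 8 and uses the opposite face with the opposite regiochemistry of opening. Buffered peracid (mCPBA, NaHCO3, CH2Cl2, 0 °C) attacks anti to the hydroxyl and gives (3R,3aS,6R,7S,8aR)-6,7-epoxy-6,8a-dimethyl-3-(propan-2-yl)decahydroazulen-3a-ol F2. Hot aqueous KOH in DMSO (100 °C) then opens it by SN2 attack of hydroxide at the secondary carbon C7, anti to the epoxide oxygen, which gives the same triol; the route is rejoined at 10.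

Step 2. The C2 radical could cyclise onto the 6,7-alkene, or the epoxide could open toward the tertiary radical and simply deoxygenate. The fallback sets out from 2 and replaces the radical transposition by an ionic one. I2, PPh3 and imidazole in Et2O–MeCN at 0 °C give (2R,3S)-3-[(3E)-4,8-dimethylnona-3,7-dien-1-yl]-2-(iodomethyl)-3-methyloxirane F3. Zn dust in refluxing EtOH then inserts into the C–I bond and the epoxide opens by β-elimination to the tertiary allylic alcohol; the route is rejoined at 3.

Further compounds
F1 | step 4 | (3S,3aS,8aR)-3-(2-chloropropan-2-yl)-6,8a-dimethyl-2,3,4,5,8,8a-hexahydroazulen-3a(1H)-ol | CC1=CC[C@@]2(C)CC[C@H](C(C)(C)Cl)[C@@]2(O)CC1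
F2 | step 6 | (3R,3aS,6R,7S,8aR)-6,7-epoxy-6,8a-dimethyl-3-(propan-2-yl)decahydroazulen-3a-ol | O1[C@H]2C[C@@]3(C)CC[C@H](C(C)C)[C@@]3(O)CC[C@@]12C
F3 | step 2 | (2R,3S)-3-[(3E)-4,8-dimethylnona-3,7-dien-1-yl]-2-(iodomethyl)-3-methyloxirane | CC(C)=CCC/C(C)=C/CC[C@]1(C)O[C@H]1CI
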